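## Retrosynthetic overview

1. Numbering (bisabolane): ring C1 (CH2), C2–C3 (oxirane, CH3 on C3), C4 (CHOH), C5 (CH–O-acyl), C6 (CH). Side chain: C7(=C14H2), C8 (O-angeloyl), C9, C10–C11 (oxirane).
2. Endgame: ring oxirane by OH-directed epoxidation of C2=C3. C4–OH comes from 1,2-reduction of a 2-methylcyclohex-2-enone, the C10–C11 oxirane from Shi epoxidation, and the C8 angelate from Mitsunobu inversion.
3. The enone comes from a bridgehead silyl enol ether by C7 methylenation and Saegusa–Ito oxidation. That bicycle comes from an open-chain triene by a silicon-tethered type 2 intramolecular Diels–Alder reaction forming C1–C2 and C5–C6.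
4. Enabling feature: ring carbon C4 and side-chain carbon C8 both carry oxygen, and C4 stands 1,3 to C6 in the six-membered ring. An O4–Si(iPr)2–O8 bridge (temporary eight-membered ring C4–O–Si–O–C8–C7–C6–C5) holds the vinyl ketone C1=C6–C7(=O) under the diene C2=C3–C4=C5. The cis C5–O/C6–C7 pair is the imprint of a Z enol ester and an endo tether.
5. Ring order: cyclohexene ring together with the temporary eight-membered ring (step 7), bridge opened (step 9), side-chain oxirane (step 12), ring oxirane last (step 14). The triene is assembled from an acyloxy enone, iPr2Si(OTf)2 and a hydroxy vinyl ketone made from methyl (R)-glycidate.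

Key step: step 7

Remark on the chemistry: the stereocentre of the 2-methylbutanoate in the given structure reads as R, so (2R)-2-methylbutanoic acid is used. It is taken as commercially available, as are methyl (R)-glycidate, angelic acid and iPr2Si(OTf)2.

## Route

Step 1
Reactants: 1 methyl (2R)-oxirane-2-carboxylate (methyl (R)-glycidate); 2 (2-methylprop-1-en-1-yl)magnesium bromide
Product: 3 methyl (2R)-2-hydroxy-5-methylhex-4-enoate
Conditions: CuI (10 mol%), THF, −78 to −30 °C; then sat. aq. NH4Cl
Reagents that add atoms: none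
Why: Copper-catalysed SN2 opening of the glycidate by the alkenyl Grignard reagent should occur at the unsubstituted oxirane carbon faster than attack at the ester at low temperature, so the stereocentre (future C8, R) is carried over untouched from the chiral pool.

Step 2
Reactants: 3 methyl (2R)-2-hydroxy-5-methylhex-4-enoate
Product: 4 (2R)-2-hydroxy-N-methoxy-N,5-dimethylhex-4-enamide
Conditions: MeNHOMe·HCl, iPrMgCl (excess), THF, −20 to 0 °C; then sat. aq. NH4Cl
Reagents that add atoms: N,O-dimethylhydroxylamine hydrochloride, CNOC.Cl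
Why: Weinreb aminolysis of the ester with the chloromagnesium amide made in situ runs on the magnesium alkoxide of the free hydroxyl group, which shields the α-stereocentre from enolisation.

Step 3
Reactants: 4 (2R)-2-hydroxy-N-methoxy-N,5-dimethylhex-4-enamide; 5 vinylmagnesium bromide
Product: 6 (4R)-4-hydroxy-7-methylocta-1,6-dien-3-one
Conditions: 5 (2.5 equiv), THF, −20 to 0 °C; inverse quench into cold 1 M HCl; used at once
Reagents that add atoms: none
Why: In this Weinreb ketone synthesis the chelated tetrahedral adduct stops after one addition, and the inverse acidic quench protonates the released amine before it can add to the new vinyl ketone.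

Step 4
Reactants: 7 2-chloro-N-methoxy-N-methylacetamide; 8 prop-1-en-2-ylmagnesium bromide (isopropenylmagnesium bromide)
Product: 9 1-chloro-3-methylbut-3-en-2-one
Conditions: THF, −78 to 0 °C; then cold 1 M HCl
Reagents that add atoms: none
Why: Weinreb ketone synthesis on the chloroacetamide is the standard entry to α-chloro ketones, and the chelated adduct prevents both over-addition and attack at the C–Cl bond.

Step 5
Reactants: 9 1-chloro-3-methylbut-3-en-2-one; 10 (2R)-2-methylbutanoic acid
Product: 11 3-methyl-2-oxobut-3-en-1-yl (2R)-2-methylbutanoate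
Conditions: KHCO3 (1.2 equiv), DMF, 0 °C to rt
Reagents that add atoms: none
Why: SN2 displacement of the activated α-chloro ketone by the carboxylate (phenacyl-ester type esterification) never activates the acid, so its stereocentre should stay intact.

Step 6
Reactants: 11 3-methyl-2-oxobut-3-en-1-yl (2R)-2-methylbutanoate; 6 (4R)-4-hydroxy-7-methylocta-1,6-dien-3-one
Product: 13 tethered triene (mixed diisopropylsilaketal of 6 and of the Z enol of 11), via enol silyl triflate 12 (not isolated)
Conditions: 11, iPr2Si(OTf)2 (1.0 equiv), Et3N (2.5 equiv), CH2Cl2, −78 to −20 °C; then 6, −78 to 0 °C; rapid filtration through Et3N-deactivated SiO2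
Reagents that add atoms: diisopropylsilyl bis(trifluoromethanesulfonate), CC(C)[Si](OS(=O)(=O)C(F)(F)F)(OS(=O)(=O)C(F)(F)F)C(C)C
Why: Soft enolisation with a silyl triflate and an amine should give the sterically preferred Z enol silane (acyloxy group cis to O–Si, away from the isopropenyl group), and the remaining, less electrophilic Si–OTf then silylates the secondary alcohol of 6 faster than it enolises a ketone, which is the usual stepwise way to mixed silaketals.

Step 7
Reactants: 13 tethered triene
Product: 14 bridged cycloadduct, (5R,7R,11R)-10-methyl-5-(3-methylbut-2-en-1-yl)-6-oxo-3,3-di(propan-2-yl)-2,4-dioxa-3-silabicyclo[5.3.1]undec-1(10)-en-11-yl (2R)-2-methylbutanoate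
Conditions: PhMe (5 mM), BHT (10 mol%), base-washed sealed vessel, 110–130 °C
Reagents that add atoms: none
Why: On heating, the electron-rich diene C2=C3–C4=C5 (2-silyloxy, 1-acyloxy, 3-methyl) and the tethered vinyl ketone C1=C6–C7=O should combine in a concerted, asynchronous [4+2] cycloaddition that forms C1–C2 and C5–C6 at once; the closest known reaction type is the type 2 intramolecular Diels–Alder reaction (tether on C2 of the diene, here as a temporary silaketal), which is known to turn trienones with a five-atom tether and a terminal vinyl ketone into bicyclo[5.3.1]undec-1(10)-en-6-ones, also when the diene terminus next to the tether is substituted. Two rings close: the cyclohexene ring by the suprafacial [4+2] mode, and the eight-membered 1,3-dioxa-2-silocane ring (C4–O–Si–O–C8–C7–C6–C5) through the same C5–C6 bond, which leaves a 1,3-bridged bicycle with the C3=C4 enol ether at the bridgehead. The selectivity most needed is regiochemical, because the silyloxy group alone would send C5 to C1; the five-atom tether cannot span that 1,4-bridged mode, and the C5 acyloxy and C3 methyl groups raise the orbital coefficient at C2, so the enforced 1,3-mode is not badly mismatched. C6 is set by the tether, which reaches O4 only if C7 lies endo under C4 with the enone s-cis, and C5 by the Z enol geometry, which keeps the acyloxy group outside; endo plus outside gives the cis C5–O/C6–C7 relation of the target. The absolute sense comes from C8: in the folded transition state the C8 substituent that lies next to C6 faces the C5 acyloxy group, so it should be H while the prenyl chain points away from the diene, which for 8R opens the diene face that leads to the 5R,6R descriptors of 14 (the target configuration at both centres). The product carries the C4 oxygen as a regiodefined enol ether, O8 protected and the C5 ester already in place, so no further protecting group is needed.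

Step 8
Reactants: 14 bridged cycloadduct
Product: 15 (5R,7S,11R)-10-methyl-5-(3-methylbut-2-en-1-yl)-6-methylidene-3,3-di(propan-2-yl)-2,4-dioxa-3-silabicyclo[5.3.1]undec-1(10)-en-11-yl (2R)-2-methylbutanoate
Conditions: Cp2Ti(μ-CH2)(μ-Cl)AlMe2 (Tebbe reagent, 1.1 equiv), pyridine, THF–PhMe, −40 to 0 °C; then Na2SO4·10H2O
Reagents that add atoms: Tebbe reagent, C[Al](C)Cl.C=[Ti](C1C=CC=C1)C1C=CC=C1
Why: Tebbe methylenation through Cp2Ti=CH2 and an oxatitanacyclobutane is non-basic, so the β-acyloxy ketone should neither eliminate nor epimerise, and one equivalent at low temperature takes the ketone before the hindered ester.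

Step 9
Reactants: 15 methylidene bicycle
Product: 16 (1R,6S)-6-[(3R)-3-{[acetyloxydi(propan-2-yl)silyl]oxy}-6-methylhepta-1,5-dien-2-yl]-3-methyl-2-oxocyclohex-3-en-1-yl (2R)-2-methylbutanoate
Conditions: Pd(OAc)2 (1.05 equiv), MeCN, rt; filtration through Celite, used crude
Reagents that add atoms: palladium diacetate, CC(=O)[O-].CC(=O)[O-].[Pd+2]
Why: In this Saegusa–Ito oxidation divalent palladium takes the enolate over from silicon at the strained bridgehead enol ether and β-hydride elimination toward C2 gives the endocyclic 2-methylcyclohexenone, with the regiochemistry fixed by the cycloaddition, while the bridge opens and silicon stays on O8.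

Step 10
Reactants: 16 acetoxysilyl ether
Product: 17 (1R,6S)-6-[(3R)-3-hydroxy-6-methylhepta-1,5-dien-2-yl]-3-methyl-2-oxocyclohex-3-en-1-yl (2R)-2-methylbutanoate
Conditions: Et3N·3HF, MeCN, 0 °C to rt
Reagents that add atoms: none
Why: Fluoride-induced Si–O cleavage under slightly acidic conditions frees O8 without enolising the α-acyloxy ketone at C5.

Step 11
Reactants: 17 (8R)-hydroxy enone; 18 angelic acid, (2Z)-2-methylbut-2-enoic acid
Product: 19 (1R,6S)-3-methyl-6-[(3S)-6-methyl-3-{[(2Z)-2-methylbut-2-enoyl]oxy}hepta-1,5-dien-2-yl]-2-oxocyclohex-3-en-1-yl (2R)-2-methylbutanoate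
Conditions: PPh3, DIAD, PhMe, −20 °C to rt
Reagents that add atoms: none
Why: In the Mitsunobu esterification angelate displaces the oxyphosphonium group by SN2 with inversion (8R to 8S), and because the acid is never turned into an acyl donor the Z alkene should not isomerise to the tiglate.

Step 12
Reactants: 19 angelate enone
Product: 20 (1R,6S)-6-[(3S)-4-[(2R)-3,3-dimethyloxiran-2-yl]-3-{[(2Z)-2-methylbut-2-enoyl]oxy}but-1-en-2-yl]-3-methyl-2-oxocyclohex-3-en-1-yl (2R)-2-methylbutanoate
Conditions: D-fructose-derived Shi ketone (1 equiv), KHSO5 (as 2KHSO5·KHSO4·K2SO4), NaHCO3, MeCN–aq. disodium ethylenediaminetetraacetate (pH about 8), 0 °C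
Reagents that add atoms: potassium peroxymonosulfate, [K+].[O-]S(=O)(=O)OO
Why: In the Shi epoxidation the chiral dioxirane should attack only the electron-rich trisubstituted C10=C11 bond (the enone and angelate are electron-poor, C7=C14 is 1,1-disubstituted next to an ester) through the spiro transition state that gives R epoxides with this ketone, and the near-neutral buffer spares C5 from epimerisation.

Step 13
Reactants: 20 epoxy enone
Product: 21 (1R,2S,6S)-6-[(3S)-4-[(2R)-3,3-dimethyloxiran-2-yl]-3-{[(2Z)-2-methylbut-2-enoyl]oxy}but-1-en-2-yl]-2-hydroxy-3-methylcyclohex-3-en-1-yl (2R)-2-methylbutanoate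
Conditions: NaBH4, CeCl3·7H2O, MeOH, −78 °C; AcOH quench at −78 °C
Reagents that add atoms: none
Why: In the Luche 1,2-reduction, with the C6 side chain equatorial and the C5 acyloxy group axial, hydride should add to C4 axially and anti to that C–O bond (polar Felkin–Anh sense), which places the new hydroxyl group cis to both neighbours, and the cold acidic quench is meant to prevent 1,2-acyl migration.

Step 14
Reactants: 21 allylic alcohol
Product: 22 target CNP0181486.1, (2S,3R,4R,5R,6S,8S,10R)-8-angeloyloxy-2,3:10,11-diepoxy-4-hydroxy-5-[(2R)-2-methylbutanoyloxy]bisabol-7(14)-ene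
Conditions: VO(acac)2 (5 mol%), t-BuOOH (decane solution, 1.5 equiv), CH2Cl2, 0 °C to rt
Reagents that add atoms: tert-butyl hydroperoxide, CC(C)(C)OO
Why: In the vanadium-catalysed hydroxyl-directed epoxidation (Sharpless–Michaelson type) the C4 vanadate ester delivers the peroxide oxygen to the adjacent C2=C3 bond on the face of the hydroxyl group, which sets C2 (S) and C3 (R) cis to O4 and leaves the remote C7=C14 bond and the electron-poor angelate alone.

## Compound list

1 | methyl (2R)-oxirane-2-carboxylate | COC(=O)[C@H]1CO1 | starting material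
2 | (2-methylprop-1-en-1-yl)magnesium bromide | CC(C)=C[Mg]Br | starting material
3 | methyl (2R)-2-hydroxy-5-methylhex-4-enoate | COC(=O)[C@@H](CC=C(C)C)O | intermediate
4 | (2R)-2-hydroxy-N-methoxy-N,5-dimethylhex-4-enamide | CON(C)C(=O)[C@@H](CC=C(C)C)O | intermediate
5 | vinylmagnesium bromide | C=C[Mg]Br | starting material
6 | (4R)-4-hydroxy-7-methylocta-1,6-dien-3-one | C=CC(=O)[C@@H](CC=C(C)C)O | intermediate
7 | 2-chloro-N-methoxy-N-methylacetamide | CON(C)C(=O)CCl | starting material
8 | prop-1-en-2-ylmagnesium bromide | C=C(C)[Mg]Br | starting material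
9 | 1-chloro-3-methylbut-3-en-2-one | C=C(C)C(=O)CCl | intermediate
10 | (2R)-2-methylbutanoic acid | CC[C@@H](C)C(=O)O | starting material
11 | 3-methyl-2-oxobut-3-en-1-yl (2R)-2-methylbutanoate | C=C(C)C(=O)COC(=O)[C@H](C)CC | intermediate
12 | (1Z)-3-methyl-2-{[di(propan-2-yl)(trifluoromethanesulfonyloxy)silyl]oxy}buta-1,3-dien-1-yl (2R)-2-methylbutanoate | FC(F)(F)S(=O)(=O)O[Si](C(C)C)(C(C)C)O/C(C(C)=C)=C\OC(=O)[C@H](C)CC | intermediate
13 | (1Z)-3-methyl-2-{[{[(4R)-7-methyl-3-oxoocta-1,6-dien-4-yl]oxy}di(propan-2-yl)silyl]oxy}buta-1,3-dien-1-yl (2R)-2-methylbutanoate | C=CC(=O)[C@@H](CC=C(C)C)O[Si](C(C)C)(C(C)C)O/C(C(C)=C)=C\OC(=O)[C@H](C)CC | intermediate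
14 | (5R,7R,11R)-10-methyl-5-(3-methylbut-2-en-1-yl)-6-oxo-3,3-di(propan-2-yl)-2,4-dioxa-3-silabicyclo[5.3.1]undec-1(10)-en-11-yl (2R)-2-methylbutanoate | O=C1[C@@H](CC=C(C)C)O[Si](C(C)C)(C(C)C)OC2=C(C)CC[C@@H]1[C@H]2OC(=O)[C@H](C)CC | intermediate
15 | (5R,7S,11R)-10-methyl-5-(3-methylbut-2-en-1-yl)-6-methylidene-3,3-di(propan-2-yl)-2,4-dioxa-3-silabicyclo[5.3.1]undec-1(10)-en-11-yl (2R)-2-methylbutanoate | C=C1[C@@H](CC=C(C)C)O[Si](C(C)C)(C(C)C)OC2=C(C)CC[C@@H]1[C@H]2OC(=O)[C@H](C)CC | intermediate
16 | (1R,6S)-6-[(3R)-3-{[acetyloxydi(propan-2-yl)silyl]oxy}-6-methylhepta-1,5-dien-2-yl]-3-methyl-2-oxocyclohex-3-en-1-yl (2R)-2-methylbutanoate | C=C([C@@H](CC=C(C)C)O[Si](C(C)C)(C(C)C)OC(C)=O)[C@@H]1CC=C(C)C(=O)[C@@H]1OC(=O)[C@H](C)CC | intermediate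
17 | (1R,6S)-6-[(3R)-3-hydroxy-6-methylhepta-1,5-dien-2-yl]-3-methyl-2-oxocyclohex-3-en-1-yl (2R)-2-methylbutanoate | C=C([C@@H](CC=C(C)C)O)[C@@H]1CC=C(C)C(=O)[C@@H]1OC(=O)[C@H](C)CC | intermediate
18 | angelic acid, (2Z)-2-methylbut-2-enoic acid | C/C=C(/C)C(=O)O | starting material
19 | (1R,6S)-3-methyl-6-[(3S)-6-methyl-3-{[(2Z)-2-methylbut-2-enoyl]oxy}hepta-1,5-dien-2-yl]-2-oxocyclohex-3-en-1-yl (2R)-2-methylbutanoate | C=C([C@H](CC=C(C)C)OC(=O)/C(C)=C\C)[C@@H]1CC=C(C)C(=O)[C@@H]1OC(=O)[C@H](C)CC | intermediate
20 | (1R,6S)-6-[(3S)-4-[(2R)-3,3-dimethyloxiran-2-yl]-3-{[(2Z)-2-methylbut-2-enoyl]oxy}but-1-en-2-yl]-3-methyl-2-oxocyclohex-3-en-1-yl (2R)-2-methylbutanoate | C=C([C@H](C[C@H]1OC1(C)C)OC(=O)/C(C)=C\C)[C@@H]1CC=C(C)C(=O)[C@@H]1OC(=O)[C@H](C)CC | intermediate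
21 | (1R,2S,6S)-6-[(3S)-4-[(2R)-3,3-dimethyloxiran-2-yl]-3-{[(2Z)-2-methylbut-2-enoyl]oxy}but-1-en-2-yl]-2-hydroxy-3-methylcyclohex-3-en-1-yl (2R)-2-methylbutanoate | C=C([C@H](C[C@H]1OC1(C)C)OC(=O)/C(C)=C\C)[C@@H]1CC=C(C)[C@H](O)[C@@H]1OC(=O)[C@H](C)CC | intermediate
22 | CNP0181486.1, (2S,3R,4R,5R,6S,8S,10R)-8-angeloyloxy-2,3:10,11-diepoxy-4-hydroxy-5-[(2R)-2-methylbutanoyloxy]bisabol-7(14)-ene | C=C([C@H](C[C@H]1OC1(C)C)OC(=O)/C(C)=C\C)[C@@H]1C[C@@H]2O[C@]2(C)[C@H](O)[C@@H]1OC(=O)[C@H](C)CC | target

## Step count and risks

Total step count: 14. Longest linear sequence: 12 steps (steps 1–3 and 6–14).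

**Step 7.** The cycloaddition may be too slow at temperatures that the vinyl ketone and the enol ester tolerate. Polymerisation, or leakage through an exo or wrong-face approach, would then erode the result.

The fallback replaces the alkene dienophile by an alkyne and sets C6 afterwards by conjugate reduction. The alkyne is more reactive, has no endo/exo issue, and its linear shape relaxes the tether. The fallback sets out from 4 and comes back at 14.
- Ethynylmagnesium bromide converts 4 into the ynone (4R)-4-hydroxy-7-methyloct-6-en-1-yn-3-one F1.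
- F1 is silylated with 12 (made from 11 as in step 6) to give the tethered dienyne F2.
- The type 2 intramolecular Diels–Alder reaction of F2 should give the bridged cyclohexa-1,4-diene F3. Only C5 is set there, by the same Z-outside geometry and C8 control.
- 1,4-Reduction of the strained bridgehead enone with [(Ph3P)CuH]6, then protonation of the enolate at the bridgehead from the only open (outer) side, should give 14.

**Step 11.** SN2′ attack of the carboxylate at C14, elimination, or incomplete inversion at the hindered allylic C8 may compete with direct displacement.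

The fallback inverts C8 by oxidation and reagent-controlled reduction, then acylates with retention. It sets out from 17 and comes back at 19.
- MnO2 oxidises the only alcohol to the C8 ketone F4.
- (R)-2-Methyl-CBS-oxazaborolidine with catecholborane at −78 °C should reduce the less hindered α-methylene ketone before the ring enone, which is flanked by the C3 methyl group and the C5 ester. This gives the (8S)-alcohol F5.
- F5 is heated in toluene, without a nucleophilic catalyst, with angelic 2,4,6-trichlorobenzoic anhydride F6. F6 is made from 18, 2,4,6-trichlorobenzoyl chloride and Et3N. This known way to angelates without Z to E isomerisation leads to 19.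

**Step 14.** All three ring substituents lie on the face that has to be epoxidised. Delivery from the pseudo-equatorial C4 vanadate may therefore be slow, with oxidation back to the enone or poor facial selectivity as the result.

The fallback lets sterics work for the route by a halohydrin sequence. It sets out from 21 and comes back at 22.
- N-Bromosuccinimide in buffered aqueous acetone should form the bromonium ion on the open face of the most nucleophilic alkene (C2=C3).
- Water then opens it at the tertiary C3 from the hindered face. This gives the trans-diaxial bromohydrin F7, with C2–Br opposite to the ring substituents and C3–OH on their face.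
- DBU in CH2Cl2 closes the oxirane by backside displacement of bromide, which places the epoxide oxygen on the required face and gives 22.

## Further compounds

F1 | step 7 | (4R)-4-hydroxy-7-methyloct-6-en-1-yn-3-one | C#CC(=O)[C@@H](CC=C(C)C)O
F2 | step 7 | (1Z)-3-methyl-2-{[{[(4R)-7-methyl-3-oxooct-6-en-1-yn-4-yl]oxy}di(propan-2-yl)silyl]oxy}buta-1,3-dien-1-yl (2R)-2-methylbutanoate | C#CC(=O)[C@@H](CC=C(C)C)O[Si](C(C)C)(C(C)C)O/C(C(C)=C)=C\OC(=O)[C@H](C)CC
F3 | step 7 | (5R,11R)-10-methyl-5-(3-methylbut-2-en-1-yl)-6-oxo-3,3-di(propan-2-yl)-2,4-dioxa-3-silabicyclo[5.3.1]undeca-1(10),7-dien-11-yl (2R)-2-methylbutanoate | O=C1[C@@H](CC=C(C)C)O[Si](C(C)C)(C(C)C)OC2=C(C)CC=C1[C@H]2OC(=O)[C@H](C)CC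
F4 | step 11 | (1R,6S)-3-methyl-6-(6-methyl-3-oxohepta-1,5-dien-2-yl)-2-oxocyclohex-3-en-1-yl (2R)-2-methylbutanoate | C=C(C(=O)CC=C(C)C)[C@@H]1CC=C(C)C(=O)[C@@H]1OC(=O)[C@H](C)CC
F5 | step 11 | (1R,6S)-6-[(3S)-3-hydroxy-6-methylhepta-1,5-dien-2-yl]-3-methyl-2-oxocyclohex-3-en-1-yl (2R)-2-methylbutanoate | C=C([C@H](CC=C(C)C)O)[C@@H]1CC=C(C)C(=O)[C@@H]1OC(=O)[C@H](C)CC
F6 | step 11 | (2Z)-2-methylbut-2-enoic 2,4,6-trichlorobenzoic anhydride | C/C=C(/C)C(=O)OC(=O)c1c(Cl)cc(Cl)cc1Cl
F7 | step 14 | bromohydrin of 21 (C2–Br trans to the ring substituents, C3–OH cis to them) | C=C([C@H](C[C@H]1OC1(C)C)OC(=O)/C(C)=C\C)[C@@H]1C[C@@H](Br)[C@](C)(O)[C@H](O)[C@@H]1OC(=O)[C@H](C)CC
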